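The route rests on one bond of ring B, the cyclopentane of the bicyclo[3.2.1]octane core: the bond between its bridge CH2 (attached to the methyl-bearing bridgehead) and the ring-fusion CH it shares with cyclopentane ring C. With an NH inserted there, ring B becomes a piperidine, and that 3-azabicyclo[3.3.1]nonane is the product an alkylated acylphloroglucinol gives with ammonia and formaldehyde by double dearomative Mannich reaction. The key step deletes the nitrogen again: an anomeric amide turns the NH of 22 into an isodiazene, N2 is lost and the two flanking carbons couple, contracting the piperidine to ring B and delivering 25 directly. Precursor 22 is the target with NH between these two carbons.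

Key step: step 11

Remark: 2,4,6-trimethoxytoluene and the anomeric amide N-(benzyloxy)-N-(pivaloyloxy)-4-(trifluoromethyl)benzamide are taken as commercial; ring A is the six-membered triketone ring; enol tautomers are drawn arbitrarily, 22 is handled as its zwitterion, and the γ-hydroxy aldehydes 18 and 19 (drawn open) rest as five-membered lactols.

Step 1
Reactants: 1 2,4,6-trimethoxytoluene; 2 isobutyryl chloride
Product: 3 1-(2,4,6-trimethoxy-3-methylphenyl)-2-methylpropan-1-one
Conditions: SnCl4, CH2Cl2, −10 °C
Reagents that add atoms: none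
Why: Friedel–Crafts acylation of a ring activated by three methoxy groups, in which the two open positions are equivalent and SnCl4 at low temperature avoids the ether cleavage that stronger Lewis acids cause.

Step 2
Reactants: 3 1-(2,4,6-trimethoxy-3-methylphenyl)-2-methylpropan-1-one
Product: 4 1-[3-(chloromethyl)-2,4,6-trimethoxy-5-methylphenyl]-2-methylpropan-1-one
Conditions: (CH2O)n (excess), HCl (4 M in dioxane), 23 °C
Reagents that add atoms: formaldehyde (as paraformaldehyde), C=O; hydrogen chloride, Cl
Why: Blanc chloromethylation at the only remaining ring position, the chloride being preferred to the bromide because this doubly ortho- and para-alkoxylated benzylic halide ionises easily, while excess formaldehyde suppresses diarylmethane formation.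

Step 3
Reactants: 5 3,3-dimethylpent-4-enoic acid; 6 (S)-4-benzyloxazolidin-2-one
Product: 8 (S)-4-benzyl-3-(3,3-dimethylpent-4-enoyl)oxazolidin-2-one, via mixed pivalic anhydride 7 (not isolated)
Conditions: PivCl, Et3N, THF, −20 °C; then 6, LiCl, 23 °C
Reagents that add atoms: none
Why: N-acylation of the oxazolidinone through the mixed pivalic anhydride, which is attacked at its less hindered carbonyl group.

Step 4
Reactants: 8 (S)-4-benzyl-3-(3,3-dimethylpent-4-enoyl)oxazolidin-2-one; 4 1-[3-(chloromethyl)-2,4,6-trimethoxy-5-methylphenyl]-2-methylpropan-1-one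
Product: 9 (S)-4-benzyl-3-[(2S)-2-{[2,4,6-trimethoxy-3-methyl-5-(2-methylpropanoyl)phenyl]methyl}-3,3-dimethylpent-4-enoyl]oxazolidin-2-one
Conditions: NaN(SiMe3)2, THF, −78 °C; then 4, NaI (cat.), −78 to −20 °C
Reagents that add atoms: none
Why: Evans asymmetric alkylation, in which the chelated Z sodium enolate is shielded on one face by the benzyl group of the auxiliary so that the activated benzylic chloride enters from the other face and sets the new centre as S (acyl > tert-alkyl > CH2Ar), the hindered aryl ketone being neither attacked nor enolised by this weakly basic enolate.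

Step 5
Reactants: 9 alkylated imide
Product: 11 (2S)-2-{[2,4,6-trimethoxy-3-methyl-5-(2-methylpropanoyl)phenyl]methyl}-3,3-dimethylpent-4-enoic acid, via peroxy acid 10 (not isolated)
Conditions: LiOH, H2O2, THF/H2O, 0 °C; Na2SO3; then 1 M HCl
Reagents that add atoms: hydrogen peroxide (as lithium hydroperoxide), OO
Why: Hydroperoxide hydrolysis of the imide cleaves the exocyclic acyl group selectively even in hindered cases without epimerising the α-centre, and the peroxy acid is reduced by sulfite before work-up.

Step 6
Reactants: 11 trimethoxy acid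
Product: 13 (3S)-5,7-dihydroxy-8-methyl-3-(2-methylbut-3-en-2-yl)-6-(2-methylpropanoyl)chroman-2-one, via trihydroxy acid 12 (not isolated)
Conditions: BBr3, CH2Cl2, −78 to 0 °C; H2O; then EDC·HCl, CH2Cl2, 23 °C
Reagents that add atoms: none
Why: Lewis-acid cleavage of the three aryl methyl ethers followed by carbodiimide lactonisation of the unchelated ortho phenol onto the carboxyl group (dihydrocoumarin formation), done before any acid-labile carbinol exists, with the neopentyl-type vinyl group expected to survive the cold aprotic conditions and any isomeric lactone on the other ortho phenol converging in step 7.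

Step 7
Reactants: 13 dihydrocoumarin lactone
Product: 15 1-{2,4,6-trihydroxy-3-[(2S)-2-(2-hydroxypropan-2-yl)-3,3-dimethylpent-4-en-1-yl]-5-methylphenyl}-2-methylpropan-1-one, via methyl ketone 14 (not isolated)
Conditions: CeCl3, MeMgBr (excess), THF, −78 to 0 °C; aq. NH4Cl
Reagents that add atoms: methylmagnesium bromide, C[Mg]Br
Why: Double addition of a CeCl3-activated methyl Grignard reagent to the aryl lactone (ester to tertiary alcohol), the organocerium character suppressing enolisation of the intermediate methyl ketone and thus epimerisation, while the aryl ketone is masked in the flask as the vinylogous carboxylate of its flanking magnesium phenoxides.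

Step 8
Reactants: 15 trihydroxy carbinol
Product: 16 triacetate of 15 (three aryl acetates, free tertiary alcohol)
Conditions: Ac2O, pyridine, DMAP (cat.), CH2Cl2, 0 °C
Reagents that add atoms: acetic anhydride, CC(=O)OC(C)=O
Why: O-acetylation of the three phenols (the hindered tertiary alcohol does not react under these conditions) deactivates the electron-rich ring so that the oxidative cleavage of step 9 cannot attack it, and it also curbs air oxidation and acid-catalysed chroman formation.

Step 9
Reactants: 16 triacetate
Product: 18 (3S)-3-{[2,4,6-triacetoxy-3-methyl-5-(2-methylpropanoyl)phenyl]methyl}-4-hydroxy-2,2,4-trimethylpentanal, via ozonide 17 (not isolated)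
Conditions: O3, CH2Cl2, −78 °C; then PPh3, −78 to 23 °C
Reagents that add atoms: ozone, [O-][O+]=O
Why: Ozonolysis of the only alkene with reductive work-up gives a non-enolisable neopentyl aldehyde that rests as its lactol with the tertiary hydroxyl group, the aryl acetates being inert to ozone.

Step 10
Reactants: 18 triacetoxy aldehyde
Product: 22 aza-bridged precursor (zwitterion), via triol aldehyde 19 (not isolated), via NH-aldimine 20 (not isolated), via spirocyclic amine 21 (not isolated)
Conditions: NH3 (7 M in MeOH), 23 °C; concentrate; NH4OAc, AcOH, aq. CH2O (1.05 equiv), MeOH, 45 °C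
Reagents that add atoms: ammonia, N; formaldehyde, C=O
Why: Ammonolysis frees the phenols and turns the lactol into the NH-aldiminium ion, which adds 5-exo-trig to the alkyl-bearing ring carbon in a dearomative ipso-Mannich reaction (the mode known from the conversion of C-alkylated phloroglucinols with hexamethylenetetramine into azaadamantanetriones) with nitrogen cis to the hydroxyisopropyl group (both pseudo-equatorial on the new cyclopentane), after which the primary amine and formaldehyde close the aza bridge 6-endo-trig onto the methyl-bearing carbon rather than the poorly nucleophilic acyl-bearing one, so that the existing S centre relays all three new centres under reversible conditions.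

Step 11
Reactants: 22 aza-bridged precursor
Product: 25 CNP0267234.1 (target), via N-amino adduct 23 (not isolated), via isodiazene 24 (not isolated)
Conditions: Cs2CO3 (1.1 equiv), MeCN/THF, 23 °C; then N-(benzyloxy)-N-(pivaloyloxy)-4-(trifluoromethyl)benzamide (1.5 equiv), 45 °C; aq. NaH2PO4
Reagents that add atoms: none
Why: Proposed new method: the free secondary amine of the cesium enolate attacks the amide nitrogen of the reagent with loss of pivalate (substitution at nitrogen), adduct 23 undergoes reductive elimination with migration of the benzyloxy group to the acyl carbon to give isodiazene 24, and loss of N2 leaves a singlet 1,5-diradical (primary CH2 radical on the methyl-bearing bridgehead, secondary radical at the ring-fusion carbon) that recombines. The closest known reaction type is nitrogen deletion of secondary amines with anomeric amides, including ring contraction of cyclic amines, which is established chiefly where a benzylic radical forms, whereas both radical centres here are unstabilised. Ring B closes by radical–radical recombination across a 1,5-relationship, a cyclopentane formed by extrusion and not by a Baldwin-type addition. The only stereocentre made is the ring-fusion CH, and the cage dictates it: the planar secondary radical can bond to the CH2 radical only on the face that keeps ring C cis-fused to ring B, the trans-fused bicyclo[3.3.0] alternative being prohibitively strained, so even an epimer of 22 at this carbon would converge on 25. The step needs N-amination in preference to reaction at the enolate and recombination in preference to escape; the salt form keeps the amine nucleophilic and blocks retro-Mannich cleavage, both radical carbons are flanked only by quaternary carbons so that no β-hydrogen is available for disproportionation, and the bicycle holds the two centres three atoms apart. The remaining risks are tautomerisation of 24 to a hydrazone through its α-hydrogens and β-scission toward the neighbouring carbonyl carbons.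

Compound list
1 | 2,4,6-trimethoxytoluene (1,3,5-trimethoxy-2-methylbenzene) | COc1cc(OC)c(C)c(OC)c1 | starting material
2 | isobutyryl chloride (2-methylpropanoyl chloride) | CC(C)C(Cl)=O | starting material
3 | 1-(2,4,6-trimethoxy-3-methylphenyl)-2-methylpropan-1-one | CC(C)C(=O)c1c(OC)cc(OC)c(C)c1OC | intermediate
4 | 1-[3-(chloromethyl)-2,4,6-trimethoxy-5-methylphenyl]-2-methylpropan-1-one | CC(C)C(=O)c1c(OC)c(CCl)c(OC)c(C)c1OC | intermediate
5 | 3,3-dimethylpent-4-enoic acid | OC(=O)CC(C)(C)C=C | starting material
6 | (S)-4-benzyloxazolidin-2-one | O=C1N[C@@H](Cc2ccccc2)CO1 | starting material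
7 | 3,3-dimethylpent-4-enoic pivalic anhydride | C=CC(C)(C)CC(=O)OC(=O)C(C)(C)C | intermediate (not isolated)
8 | (S)-4-benzyl-3-(3,3-dimethylpent-4-enoyl)oxazolidin-2-one | C=CC(C)(C)CC(=O)N1[C@@H](Cc2ccccc2)COC1=O | intermediate
9 | (S)-4-benzyl-3-[(2S)-2-{[2,4,6-trimethoxy-3-methyl-5-(2-methylpropanoyl)phenyl]methyl}-3,3-dimethylpent-4-enoyl]oxazolidin-2-one | C=CC(C)(C)[C@H](Cc1c(OC)c(C)c(OC)c(C(=O)C(C)C)c1OC)C(=O)N1[C@@H](Cc2ccccc2)COC1=O | intermediate
10 | (2S)-2-{[2,4,6-trimethoxy-3-methyl-5-(2-methylpropanoyl)phenyl]methyl}-3,3-dimethylpent-4-eneperoxoic acid | C=CC(C)(C)[C@H](Cc1c(OC)c(C)c(OC)c(C(=O)C(C)C)c1OC)C(=O)OO | intermediate (not isolated)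
11 | (2S)-2-{[2,4,6-trimethoxy-3-methyl-5-(2-methylpropanoyl)phenyl]methyl}-3,3-dimethylpent-4-enoic acid | C=CC(C)(C)[C@H](Cc1c(OC)c(C)c(OC)c(C(=O)C(C)C)c1OC)C(O)=O | intermediate
12 | (2S)-2-{[2,4,6-trihydroxy-3-methyl-5-(2-methylpropanoyl)phenyl]methyl}-3,3-dimethylpent-4-enoic acid | C=CC(C)(C)[C@H](Cc1c(O)c(C)c(O)c(C(=O)C(C)C)c1O)C(O)=O | intermediate (not isolated)
13 | (3S)-5,7-dihydroxy-8-methyl-3-(2-methylbut-3-en-2-yl)-6-(2-methylpropanoyl)chroman-2-one | C=CC(C)(C)[C@@H]1Cc2c(O)c(C(=O)C(C)C)c(O)c(C)c2OC1=O | intermediate
14 | (3S)-3-{[2,4,6-trihydroxy-3-methyl-5-(2-methylpropanoyl)phenyl]methyl}-4,4-dimethylhex-5-en-2-one | C=CC(C)(C)[C@@H](C(C)=O)Cc1c(O)c(C)c(O)c(C(=O)C(C)C)c1O | intermediate (not isolated)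
15 | 1-{2,4,6-trihydroxy-3-[(2S)-2-(2-hydroxypropan-2-yl)-3,3-dimethylpent-4-en-1-yl]-5-methylphenyl}-2-methylpropan-1-one | C=CC(C)(C)[C@@H](C(C)(C)O)Cc1c(O)c(C)c(O)c(C(=O)C(C)C)c1O | intermediate
16 | triacetate of 15: 2-[(2S)-2-(2-hydroxypropan-2-yl)-3,3-dimethylpent-4-en-1-yl]-6-methyl-4-(2-methylpropanoyl)benzene-1,3,5-triyl triacetate | C=CC(C)(C)[C@@H](C(C)(C)O)Cc1c(OC(C)=O)c(C)c(OC(C)=O)c(C(=O)C(C)C)c1OC(C)=O | intermediate
17 | 1,2,4-trioxolane (secondary ozonide) of the vinyl group of 16, mixture at the ozonide carbon | CC(C)(C1OOCO1)[C@@H](C(C)(C)O)Cc1c(OC(C)=O)c(C)c(OC(C)=O)c(C(=O)C(C)C)c1OC(C)=O | intermediate (not isolated)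
18 | (3S)-3-{[2,4,6-triacetoxy-3-methyl-5-(2-methylpropanoyl)phenyl]methyl}-4-hydroxy-2,2,4-trimethylpentanal (rests as its lactol) | O=CC(C)(C)[C@@H](C(C)(C)O)Cc1c(OC(C)=O)c(C)c(OC(C)=O)c(C(=O)C(C)C)c1OC(C)=O | intermediate
19 | (3S)-3-{[2,4,6-trihydroxy-3-methyl-5-(2-methylpropanoyl)phenyl]methyl}-4-hydroxy-2,2,4-trimethylpentanal (rests as its lactol) | O=CC(C)(C)[C@@H](C(C)(C)O)Cc1c(O)c(C)c(O)c(C(=O)C(C)C)c1O | intermediate (not isolated)
20 | NH-aldimine of 19 | N=CC(C)(C)[C@@H](C(C)(C)O)Cc1c(O)c(C)c(O)c(C(=O)C(C)C)c1O | intermediate (not isolated)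
21 | spirocyclic primary amine: dearomatised ring A spiro-fused to a cyclopentane carrying NH2 (S), gem-dimethyl and the (S)-CH–C(CH3)2OH unit, with NH2 cis to the hydroxyisopropyl group and on the side of the methyl-bearing ring carbon | CC(C)C(=O)C1=C(O)C(C)=C(O)[C@@]2(C[C@H](C(C)(C)O)C(C)(C)[C@@H]2N)C1=O | intermediate (not isolated)
22 | aza-bridged precursor: (1S,2S,5S)-6-hydroxy-5-methyl-7-(2-methylpropanoyl)-3-azabicyclo[3.3.1]non-6-ene-8,9-dione with a cyclopentane fused at C1–C2 [C1–CH2–CH((S), C(CH3)2OH)–C(CH3)2–C2]; NH between the bridge CH2 (C4) and the ring-fusion CH (C2); zwitterion | CC(C)C(=O)C1=C(O)[C@]2(C)CN[C@H]3C(C)(C)[C@@H](C(C)(C)O)C[C@@]3(C1=O)C2=O | intermediate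
23 | N-amino adduct of 22: ring nitrogen bonded to N(OCH2Ph)C(=O)C6H4-4-CF3 | CC(C)C(=O)C1=C(O)[C@]2(C)CN(N(OCc4ccccc4)C(=O)c4ccc(cc4)C(F)(F)F)[C@H]3C(C)(C)[C@@H](C(C)(C)O)C[C@@]3(C1=O)C2=O | intermediate (not isolated)
24 | isodiazene (1,1-diazene) of 22 | CC(C)C(=O)C1=C(O)[C@]2(C)C[N+](=[N-])[C@H]3C(C)(C)[C@@H](C(C)(C)O)C[C@@]3(C1=O)C2=O | intermediate (not isolated)
25 | CNP0267234.1: (1S,5S,7S)-4-hydroxy-5-methyl-3-(2-methylpropanoyl)bicyclo[3.2.1]oct-3-ene-2,8-dione with a cyclopentane fused at C1–C7 [C1–CH2–CH((S), C(CH3)2OH)–C(CH3)2–C7] | CC(C)C(=O)C1=C(O)[C@]2(C)C[C@H]3C(C)(C)[C@@H](C(C)(C)O)C[C@@]3(C1=O)C2=O | target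

Total step count: 11. Longest linear sequence: 10 steps (1 → 3 → 4 → 9 → 11 → 13 → 15 → 16 → 18 → 22 → 25); the side branch 5 → 8 joins at step 4.

Steps most likely to fail

Step 11 (nitrogen deletion). The hindered amine may fail to capture the reagent. Alternatively the isodiazene may tautomerise to a hydrazone, dimerise or fragment toward the carbonyl groups instead of extruding N2 and recombining. The fallback gives up the aza bridge and builds ring B by the known oxidative radical cyclisation of dearomatised diprenyl acylphloroglucinols. It sets out from ketone 3. BBr3 (CH2Cl2, −78 to 23 °C) should give 1-(2,4,6-trihydroxy-3-methylphenyl)-2-methylpropan-1-one F1. Prenyl bromide (2 equiv) with NaOMe in MeOH at 0 °C should give racemic 3,5-dihydroxy-6-methyl-2,6-bis(3-methylbut-2-en-1-yl)-4-(2-methylpropanoyl)cyclohexa-2,4-dien-1-one F2. Mn(OAc)3·2H2O and Cu(OAc)2·H2O in AcOH at 23 °C should then trigger two successive 5-exo radical closures (ring B, then ring C) and give the racemic isopropenyl tricycle F3, to be separated by chromatography from its epimer at the isopropenyl-bearing carbon. Mukaiyama hydration (Co(acac)2, PhSiH3, O2, iPrOH) should give the racemic target F4, and preparative HPLC on a chiral stationary phase brings the route back at 25. This path trades the absolute stereocontrol of the main route for a resolution.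

Step 10 (double Mannich). Facial control in the spirocyclisation may be lost, which would give the cage of opposite sense relative to the carbinol-bearing centre. Ammonia and formaldehyde may also be diverted into enaminone formation at the acyl ketone, N-hydroxymethylation or aminal formation. The fallback replaces ammonia by one equivalent of a primary amine and adds a deprotection. It sets out from 18: K2CO3 in MeOH at 0 °C, then AcOH, gives triol aldehyde 19 (isolated here). Benzylamine (1.0 equiv) and AcOH in MeOH preform the N-benzyl aldimine, and aqueous CH2O (1.05 equiv) at 45 °C should close the N-benzyl derivative of 22 F5. Diastereomers could be separated at this stage and the unwanted one re-equilibrated under the reaction conditions. Hydrogenolysis (H2, Pd(OH)2/C, MeOH) returns to the route at 22.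

Step 7 (double methyl addition). The reaction may stall after the first addition through enolisation of the hindered methyl ketone, with erosion of the α-stereocentre, or the reagent may add to the aryl ketone. The fallback goes stepwise through isolated intermediates, setting out from lactone 13. Me(MeO)NH·HCl with iPrMgCl (THF, −20 °C) should open it to the Weinreb amide (2S)-N-methoxy-N,3,3-trimethyl-2-{[2,4,6-trihydroxy-3-methyl-5-(2-methylpropanoyl)phenyl]methyl}pent-4-enamide F6. MeMgBr (THF, 0 °C) stops cleanly at methyl ketone 14, now isolated and checked for configurational integrity. MeLi with LaCl3·2LiCl (THF, −78 to 0 °C) completes the carbinol and returns to the route at 15.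

Further compounds
F1 | step 11 | 1-(2,4,6-trihydroxy-3-methylphenyl)-2-methylpropan-1-one | CC(C)C(=O)c1c(O)cc(O)c(C)c1O
F2 | step 11 | racemic 3,5-dihydroxy-6-methyl-2,6-bis(3-methylbut-2-en-1-yl)-4-(2-methylpropanoyl)cyclohexa-2,4-dien-1-one | CC(C)C(=O)C1=C(O)C(C)(CC=C(C)C)C(=O)C(CC=C(C)C)=C1O
F3 | step 11 | racemic isopropenyl analogue of 25 (prop-1-en-2-yl in place of 2-hydroxypropan-2-yl, same relative configuration) | CC(C)C(=O)C1=C(O)[C@]2(C)C[C@H]3C(C)(C)[C@@H](C(C)=C)C[C@@]3(C1=O)C2=O.CC(C)C(=O)C1=C(O)[C@@]2(C)C[C@@H]3C(C)(C)[C@H](C(C)=C)C[C@]3(C1=O)C2=O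
F4 | step 11 | racemic 25 | CC(C)C(=O)C1=C(O)[C@]2(C)C[C@H]3C(C)(C)[C@@H](C(C)(C)O)C[C@@]3(C1=O)C2=O.CC(C)C(=O)C1=C(O)[C@@]2(C)C[C@@H]3C(C)(C)[C@H](C(C)(C)O)C[C@]3(C1=O)C2=O
F5 | step 10 | N-benzyl derivative of 22 | CC(C)C(=O)C1=C(O)[C@]2(C)CN(Cc4ccccc4)[C@H]3C(C)(C)[C@@H](C(C)(C)O)C[C@@]3(C1=O)C2=O
F6 | step 7 | (2S)-N-methoxy-N,3,3-trimethyl-2-{[2,4,6-trihydroxy-3-methyl-5-(2-methylpropanoyl)phenyl]methyl}pent-4-enamide | C=CC(C)(C)[C@@H](C(=O)N(C)OC)Cc1c(O)c(C)c(O)c(C(=O)C(C)C)c1O
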